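**Plan**

- Retrosynthesis: the two S–O bonds (at O3 and O3') are cut first, then the C2=C3 unsaturation and O1–C2 of ring C (back to a 2',4',6'-trihydroxychalcone), then C4a–C8a of ring A (back to an open 3,5,7-triketo ester), then C4–C4a (polyanion acylation) and C2=C3 of a cinnamate (aldol addition and elimination).
- Forward: ring B is bought; the chain is joined at C2=C3, then at C4–C4a; ring A closes by Claisen condensation (C4a–C8a), ring C by oxa-Michael addition (O1–C2) and dehydrogenation; sulfation and debenzylation finish the route.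
- Enabling feature: ring A (C4a, C5, C6, C7, C8, C8a) bears oxygen on C5, C7 and C8a and the acyl carbon C4 on C4a, so it is an acylphloroglucinol, the aromatised form of a 3,5,7-triketo ester acylated between two of its carbonyls.
- Stereochemistry: the target has no stereocentre; C2 and C3 of the flavanone intermediate are transient and erased by dehydrogenation, and the (Z) geometry of the cinnamate is thermodynamic and not carried into the product.
- Protecting groups: MOM on O3 and O3' (the later sulfation sites), benzyl on O4' and O7, O5 free throughout because its hydrogen bond to C4=O keeps it unreactive.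

Key step: step 6

Remark: the target is taken as the free bis(hydrogen sulfate) as drawn; because aryl hydrogen sulfates are labile as free acids, the sulfate groups are carried as triethylammonium salts and the acid form is released only in the cold work-up of the last step.

**Route**

Step 1
Reactants: 1 methyl glycolate
Product: 2 methyl 2-(methoxymethoxy)acetate
Conditions: MOMCl, iPr2NEt, CH2Cl2, 0 °C to rt
Reagents that add atoms: chloromethyl methyl ether, COCCl
Why: O-alkylation of the primary alcohol by the reactive α-chloro ether under a hindered amine base (MOM ether formation) leaves the ester untouched.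

Step 2
Reactants: 3 4-(benzyloxy)-3-hydroxybenzaldehyde
Product: 4 4-(benzyloxy)-3-(methoxymethoxy)benzaldehyde
Conditions: MOMCl, iPr2NEt, CH2Cl2, 0 °C to rt
Reagents that add atoms: chloromethyl methyl ether, COCCl
Why: MOM ether formation on the only free phenol masks the later 3'-sulfation site with a group that is stable to strong base and removable by acid in the presence of benzyl ethers.

Step 3
Reactants: 2 methyl 2-(methoxymethoxy)acetate; 4 4-(benzyloxy)-3-(methoxymethoxy)benzaldehyde
Product: 5 methyl 3-[4-(benzyloxy)-3-(methoxymethoxy)phenyl]-3-hydroxy-2-(methoxymethoxy)propanoate (syn/anti mixture, racemic)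
Conditions: LiN(iPr)2, THF, −78 °C; then 4; AcOH quench at −78 °C
Reagents that add atoms: none
Why: Aldol addition of the lithium enolate of an α-alkoxy ester to a non-enolisable aromatic aldehyde is reliable, and the two new stereocentres are left uncontrolled because both disappear in step 4.

Step 4
Reactants: 5 methyl 3-[4-(benzyloxy)-3-(methoxymethoxy)phenyl]-3-hydroxy-2-(methoxymethoxy)propanoate
Product: 7 methyl (Z)-3-[4-(benzyloxy)-3-(methoxymethoxy)phenyl]-2-(methoxymethoxy)prop-2-enoate, via benzylic mesylate 6 (not isolated)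
Conditions: MsCl, Et3N, CH2Cl2, 0 °C; then DBU, rt to 40 °C
Reagents that add atoms: methanesulfonyl chloride, CS(=O)(=O)Cl (its atoms stay only in 6 and leave again on elimination)
Why: Mesylation followed by E1cB elimination through the ester enolate converges both diastereomers of 5 on the thermodynamically preferred (Z) alkene, in which the aryl group lies trans to the ester.

Step 5
Reactants: 8 methyl 3,5-dioxohexanoate; 7 methyl (Z)-3-[4-(benzyloxy)-3-(methoxymethoxy)phenyl]-2-(methoxymethoxy)prop-2-enoate
Product: 9 methyl (Z)-9-[4-(benzyloxy)-3-(methoxymethoxy)phenyl]-8-(methoxymethoxy)-3,5,7-trioxonon-8-enoate (drawn as the triketo tautomer)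
Conditions: 8 (2.2 equiv), LiN(iPr)2 (6.8 equiv), THF, 0 °C; then 7, −78 to 0 °C; AcOH quench, pH 5 aqueous work-up, crude product carried on
Reagents that add atoms: none
Why: The trilithium trianion of 8 reacts at its most basic terminal carbon with the non-enolisable ester 7 (Claisen-type C-acylation of a β-polycarbonyl polyanion), the second equivalent of trianion takes up the proton of the more acidic product, and conjugate addition is disfavoured because the α-alkoxy-β-aryl acrylate is an electron-rich alkene.

Step 6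
Reactants: 9 methyl (Z)-9-[4-(benzyloxy)-3-(methoxymethoxy)phenyl]-8-(methoxymethoxy)-3,5,7-trioxonon-8-enoate
Product: 10 (Z)-3-[4-(benzyloxy)-3-(methoxymethoxy)phenyl]-2-(methoxymethoxy)-1-(2,4,6-trihydroxyphenyl)prop-2-en-1-one
Conditions: Mg(OMe)2 (excess), MeOH, rt to 50 °C, Ar; cold 1 M HCl to pH 4
Reagents that add atoms: none
Why: Mg(OMe)2 turns 9 into a magnesium-chelated polyenolate whose carbanion at chain C6 (the future C4a), flanked by the C5 and C7 carbonyls, adds to the ester carbon C1 (the future C8a); methoxide leaves and the cyclohexane-1,3,5-trione formed enolises three times to the aromatic ring A. The closest known reaction type is the biomimetic Claisen (Dieckmann-type) cyclisation of 3,5,7-triketo esters to acylphloroglucinols under Mg(OMe)2, which is established for aryl and styryl ketone termini. Ring A closes in a 6-exo-trig mode on the ester carbonyl (enolendo with respect to the C5 enolate), a favoured closure. No stereocentre is formed, and the (Z) alkene is the thermodynamic isomer, so reversible methoxide addition to the enone cannot harm it. The selectivity needed is Claisen closure (C6 on C1) over aldol closure (C2 on the C7 ketone, which would give a resorcylate) and over lactonisation to a pyranone. It is secured by the ester terminus in anhydrous methoxide, by the magnesium chelate that holds the 5,7-dicarbonyl enolate next to the ester, and by the C7 ketone being a poor acceptor because it is conjugated with the donor-substituted alkoxy-arylidene unit and has no hydrogen on its far side, while aromatisation makes the Claisen path irreversible.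

Step 7
Reactants: 10 (Z)-3-[4-(benzyloxy)-3-(methoxymethoxy)phenyl]-2-(methoxymethoxy)-1-(2,4,6-trihydroxyphenyl)prop-2-en-1-one
Product: 11 rac-(2R,3R)-2-[4-(benzyloxy)-3-(methoxymethoxy)phenyl]-5,7-dihydroxy-3-(methoxymethoxy)-2,3-dihydro-4H-chromen-4-one (2,3-trans)
Conditions: NaOAc, EtOH, reflux
Reagents that add atoms: none
Why: Intramolecular oxa-Michael addition of an ortho phenoxide to the enone (chalcone–flavanone isomerisation, 6-endo-trig) is strongly favoured for 2',6'-dihydroxychalcones, and the 2,3-trans arrangement results from thermodynamic control, since reversible ring closure and enolisation at C3 place the aryl and OMOM groups equatorial, in a racemate whose two centres are erased in step 9.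

Step 8
Reactants: 11 rac-(2R,3R)-2-[4-(benzyloxy)-3-(methoxymethoxy)phenyl]-5,7-dihydroxy-3-(methoxymethoxy)-2,3-dihydro-4H-chromen-4-one
Product: 12 rac-(2R,3R)-7-(benzyloxy)-2-[4-(benzyloxy)-3-(methoxymethoxy)phenyl]-5-hydroxy-3-(methoxymethoxy)-2,3-dihydro-4H-chromen-4-one
Conditions: BnBr (1.1 equiv), K2CO3 (1.2 equiv), acetone, rt
Reagents that add atoms: benzyl bromide, BrCc1ccccc1
Why: Williamson etherification takes place at the more acidic, non-chelated 7-OH while the 5-OH stays locked in its hydrogen bond to C4=O, and the mild base at room temperature limits retro-Michael opening.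

Step 9
Reactants: 12 rac-(2R,3R)-7-(benzyloxy)-2-[4-(benzyloxy)-3-(methoxymethoxy)phenyl]-5-hydroxy-3-(methoxymethoxy)-2,3-dihydro-4H-chromen-4-one
Product: 13 7-(benzyloxy)-2-[4-(benzyloxy)-3-(methoxymethoxy)phenyl]-5-hydroxy-3-(methoxymethoxy)-4H-chromen-4-one
Conditions: DDQ, 1,4-dioxane, reflux
Reagents that add atoms: none
Why: Quinone dehydrogenation of a flavanone to a flavone proceeds by hydride abstraction from C2, which is stabilised by O1 and the electron-rich ring B, followed by loss of the C3 proton, is driven by formation of the aromatic 4-pyranone, and is tolerated by MOM and benzyl ethers.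

Step 10
Reactants: 13 7-(benzyloxy)-2-[4-(benzyloxy)-3-(methoxymethoxy)phenyl]-5-hydroxy-3-(methoxymethoxy)-4H-chromen-4-one
Product: 14 7-(benzyloxy)-2-[4-(benzyloxy)-3-hydroxyphenyl]-3,5-dihydroxy-4H-chromen-4-one
Conditions: 3 M HCl in MeOH, THF, 45 °C
Reagents that add atoms: none
Why: Acid-catalysed acetal methanolysis removes both the enol-type 3-O-MOM and the aryl 3'-O-MOM group while the benzyl ethers are inert, exposing exactly the two hydroxyls to be sulfated.

Step 11
Reactants: 14 7-(benzyloxy)-2-[4-(benzyloxy)-3-hydroxyphenyl]-3,5-dihydroxy-4H-chromen-4-one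
Product: 15 bis(triethylammonium) 7-(benzyloxy)-2-[4-(benzyloxy)-3-(sulfonatooxy)phenyl]-5-hydroxy-4-oxo-4H-chromen-3-yl sulfate
Conditions: SO3·NEt3 (5 equiv), Et3N, DMF, 60 °C
Reagents that add atoms: sulfur trioxide–triethylamine complex, CC[N+](CC)(CC)S(=O)(=O)[O-]
Why: O-sulfation by an amine–sulfur trioxide complex converts the 3-OH and 3'-OH into sulfate monoesters as their ammonium salts, while the 5-OH, the least nucleophilic hydroxyl of a flavonol because of its chelation to C4=O, is expected to stay free.

Step 12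
Reactants: 15 bis(triethylammonium) 7-(benzyloxy)-2-[4-(benzyloxy)-3-(sulfonatooxy)phenyl]-5-hydroxy-4-oxo-4H-chromen-3-yl sulfate
Product: 16 quercetin 3,3'-bissulfate, 2-[4-hydroxy-3-(sulfooxy)phenyl]-5,7-dihydroxy-4-oxo-4H-chromen-3-yl hydrogen sulfate
Conditions: H2 (1 atm), 10% Pd/C, MeOH–THF, rt; filtration; sulfonic acid cation-exchange resin (H+ form), 0 °C; freeze-drying
Reagents that add atoms: none
Why: Catalytic hydrogenolysis cleaves the two aryl benzyl ethers without touching aryl sulfate monoesters or the flavone core, and cation exchange replaces triethylammonium by protons to give the acid form.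

**Compound list**

1 | methyl glycolate | COC(=O)CO | starting material
2 | methyl 2-(methoxymethoxy)acetate | COCOCC(=O)OC | intermediate
3 | 4-(benzyloxy)-3-hydroxybenzaldehyde | O=Cc1ccc(OCc2ccccc2)c(O)c1 | starting material
4 | 4-(benzyloxy)-3-(methoxymethoxy)benzaldehyde | O=Cc1ccc(OCc2ccccc2)c(OCOC)c1 | intermediate
5 | methyl 3-[4-(benzyloxy)-3-(methoxymethoxy)phenyl]-3-hydroxy-2-(methoxymethoxy)propanoate (syn/anti mixture, racemic) | COC(=O)C(OCOC)C(O)c1ccc(OCc2ccccc2)c(OCOC)c1 | intermediate
6 | methyl 3-[4-(benzyloxy)-3-(methoxymethoxy)phenyl]-2-(methoxymethoxy)-3-[(methylsulfonyl)oxy]propanoate (diastereomer mixture) | COC(=O)C(OCOC)C(OS(C)(=O)=O)c1ccc(OCc2ccccc2)c(OCOC)c1 | intermediate (not isolated)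
7 | methyl (Z)-3-[4-(benzyloxy)-3-(methoxymethoxy)phenyl]-2-(methoxymethoxy)prop-2-enoate | COC(=O)/C(OCOC)=C/c1ccc(OCc2ccccc2)c(OCOC)c1 | intermediate
8 | methyl 3,5-dioxohexanoate | COC(=O)CC(=O)CC(C)=O | starting material
9 | methyl (Z)-9-[4-(benzyloxy)-3-(methoxymethoxy)phenyl]-8-(methoxymethoxy)-3,5,7-trioxonon-8-enoate | COC(=O)CC(=O)CC(=O)CC(=O)/C(OCOC)=C/c1ccc(OCc2ccccc2)c(OCOC)c1 | intermediate
10 | (Z)-3-[4-(benzyloxy)-3-(methoxymethoxy)phenyl]-2-(methoxymethoxy)-1-(2,4,6-trihydroxyphenyl)prop-2-en-1-one | O=C(c1c(O)cc(O)cc1O)/C(OCOC)=C/c1ccc(OCc2ccccc2)c(OCOC)c1 | intermediate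
11 | rac-(2R,3R)-2-[4-(benzyloxy)-3-(methoxymethoxy)phenyl]-5,7-dihydroxy-3-(methoxymethoxy)-2,3-dihydro-4H-chromen-4-one (2,3-trans racemate, one enantiomer drawn) | O=C1c2c(O)cc(O)cc2O[C@H](c2ccc(OCc3ccccc3)c(OCOC)c2)[C@H]1OCOC | intermediate
12 | rac-(2R,3R)-7-(benzyloxy)-2-[4-(benzyloxy)-3-(methoxymethoxy)phenyl]-5-hydroxy-3-(methoxymethoxy)-2,3-dihydro-4H-chromen-4-one (2,3-trans racemate, one enantiomer drawn) | O=C1c2c(O)cc(OCc3ccccc3)cc2O[C@H](c2ccc(OCc3ccccc3)c(OCOC)c2)[C@H]1OCOC | intermediate
13 | 7-(benzyloxy)-2-[4-(benzyloxy)-3-(methoxymethoxy)phenyl]-5-hydroxy-3-(methoxymethoxy)-4H-chromen-4-one | O=c1c(OCOC)c(-c2ccc(OCc3ccccc3)c(OCOC)c2)oc2cc(OCc3ccccc3)cc(O)c12 | intermediate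
14 | 7-(benzyloxy)-2-[4-(benzyloxy)-3-hydroxyphenyl]-3,5-dihydroxy-4H-chromen-4-one | O=c1c(O)c(-c2ccc(OCc3ccccc3)c(O)c2)oc2cc(OCc3ccccc3)cc(O)c12 | intermediate
15 | bis(triethylammonium) 7-(benzyloxy)-2-[4-(benzyloxy)-3-(sulfonatooxy)phenyl]-5-hydroxy-4-oxo-4H-chromen-3-yl sulfate | O=c1c(OS(=O)(=O)[O-])c(-c2ccc(OCc3ccccc3)c(OS(=O)(=O)[O-])c2)oc2cc(OCc3ccccc3)cc(O)c12.CC[NH+](CC)CC.CC[NH+](CC)CC | intermediate
16 | quercetin 3,3'-bissulfate | O=c1c(OS(=O)(=O)O)c(-c2ccc(O)c(OS(=O)(=O)O)c2)oc2cc(O)cc(O)c12 | target

**Step count and risks**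

Total step count: 12. Longest linear sequence: 11 steps (3 to 16 through steps 2 to 12); step 1 supplies 2 for step 3, and 8 enters at step 5.

Steps most likely to fail:

Step 6. The chain may fold the other way (aldol closure of C2 on the C7 ketone to a resorcylate), may lactonise through an enol oxygen to a 4-hydroxy-2-pyranone, or may lose the acid-sensitive enol MOM acetal during work-up. The fallback takes ring A from a ready-made phloroglucinol instead of building it. It sets out from aldehyde 4, which is condensed (Claisen–Schmidt, KOH, EtOH, rt) with 1-[2,4-bis(benzyloxy)-6-hydroxyphenyl]ethan-1-one F1 (from 2',4',6'-trihydroxyacetophenone with BnBr and K2CO3) to give (E)-1-[2,4-bis(benzyloxy)-6-hydroxyphenyl]-3-[4-(benzyloxy)-3-(methoxymethoxy)phenyl]prop-2-en-1-one F2. Algar–Flynn–Oyamada oxidation (H2O2, NaOH, MeOH, 0 °C to rt) should convert this into 5,7-bis(benzyloxy)-2-[4-(benzyloxy)-3-(methoxymethoxy)phenyl]-3-hydroxy-4H-chromen-4-one F3. MOM cleavage under the conditions of step 10 should give 5,7-bis(benzyloxy)-2-[4-(benzyloxy)-3-hydroxyphenyl]-3-hydroxy-4H-chromen-4-one F4, and sulfation as in step 11 its bis(triethylammonium) 3,3'-bis-sulfate F5. Hydrogenolysis and cation exchange as in step 12 then return to the route at 16.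

Step 5. Proton transfer from the product to unreacted trianion may stall the acylation, and O-acylation, conjugate addition to the acrylate or premature cyclisation of the triketo ester during work-up may erode the material. The fallback forms the same chain with a better-behaved dianion and adds the ester carbon last. It sets out from 7, which acylates the dianion of pentane-2,4-dione (NaH, then n-BuLi, THF, 0 °C) at its terminal carbon to give (Z)-8-[4-(benzyloxy)-3-(methoxymethoxy)phenyl]-7-(methoxymethoxy)oct-7-ene-2,4,6-trione F6. Its trianion (LiN(iPr)2, 3 equiv, THF, 0 °C) is carboxylated with CO2 at the terminal methyl carbon to give (Z)-9-[4-(benzyloxy)-3-(methoxymethoxy)phenyl]-8-(methoxymethoxy)-3,5,7-trioxonon-8-enoic acid F7. Brief esterification with Me3SiCHN2 (MeOH–toluene, 0 °C) returns to the route at 9.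

Step 7. Ring closure may stall because the α-alkoxy group lowers the electrophilicity of the enone β-carbon (the future C2), and the flavanone may reopen under the basic benzylation of step 8, exposing the chalcone phenols to alkylation. The fallback closes ring C oxidatively and directly at the flavone level. It sets out from 10, which is treated with SeO2 (1,4-dioxane or pentan-1-ol, reflux), the classical conversion of α-alkoxy-2'-hydroxychalcones into 3-alkoxyflavones, to give 2-[4-(benzyloxy)-3-(methoxymethoxy)phenyl]-5,7-dihydroxy-3-(methoxymethoxy)-4H-chromen-4-one F8. Selective benzylation of its more acidic 7-OH (BnBr, K2CO3, DMF, rt) returns to the route at 13, bypassing 11 and 12 and with them the DDQ dehydrogenation of step 9.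

**Further compounds**

F1 | step 6 | 1-[2,4-bis(benzyloxy)-6-hydroxyphenyl]ethan-1-one | CC(=O)c1c(O)cc(OCc2ccccc2)cc1OCc1ccccc1
F2 | step 6 | (E)-1-[2,4-bis(benzyloxy)-6-hydroxyphenyl]-3-[4-(benzyloxy)-3-(methoxymethoxy)phenyl]prop-2-en-1-one | O=C(/C=C/c1ccc(OCc2ccccc2)c(OCOC)c1)c1c(O)cc(OCc2ccccc2)cc1OCc1ccccc1
F3 | step 6 | 5,7-bis(benzyloxy)-2-[4-(benzyloxy)-3-(methoxymethoxy)phenyl]-3-hydroxy-4H-chromen-4-one | O=c1c(O)c(-c2ccc(OCc3ccccc3)c(OCOC)c2)oc2cc(OCc3ccccc3)cc(OCc3ccccc3)c12
F4 | step 6 | 5,7-bis(benzyloxy)-2-[4-(benzyloxy)-3-hydroxyphenyl]-3-hydroxy-4H-chromen-4-one | O=c1c(O)c(-c2ccc(OCc3ccccc3)c(O)c2)oc2cc(OCc3ccccc3)cc(OCc3ccccc3)c12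
F5 | step 6 | bis(triethylammonium) 5,7-bis(benzyloxy)-2-[4-(benzyloxy)-3-(sulfonatooxy)phenyl]-4-oxo-4H-chromen-3-yl sulfate | O=c1c(OS(=O)(=O)[O-])c(-c2ccc(OCc3ccccc3)c(OS(=O)(=O)[O-])c2)oc2cc(OCc3ccccc3)cc(OCc3ccccc3)c12.CC[NH+](CC)CC.CC[NH+](CC)CC
F6 | step 5 | (Z)-8-[4-(benzyloxy)-3-(methoxymethoxy)phenyl]-7-(methoxymethoxy)oct-7-ene-2,4,6-trione | CC(=O)CC(=O)CC(=O)/C(OCOC)=C/c1ccc(OCc2ccccc2)c(OCOC)c1
F7 | step 5 | (Z)-9-[4-(benzyloxy)-3-(methoxymethoxy)phenyl]-8-(methoxymethoxy)-3,5,7-trioxonon-8-enoic acid | OC(=O)CC(=O)CC(=O)CC(=O)/C(OCOC)=C/c1ccc(OCc2ccccc2)c(OCOC)c1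
F8 | step 7 | 2-[4-(benzyloxy)-3-(methoxymethoxy)phenyl]-5,7-dihydroxy-3-(methoxymethoxy)-4H-chromen-4-one | O=c1c(OCOC)c(-c2ccc(OCc3ccccc3)c(OCOC)c2)oc2cc(O)cc(O)c12
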